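## The problem

Locants used throughout: C-1 to C-9 are the bicyclo[3.3.1]nonane atoms (C-1 benzoyl bridgehead, C-2/C-3/C-4 the diketone bridge, C-5 geranyl bridgehead, C-6 CH2, C-7 CH, C-8 CMe2, C-9 bridging C=O). C-10 is the CH2 on C-7, C-11 the CH bonded to C-3, C-12 the second CMe2, C-13 the CH bearing the carbinol carbon C-15, and C-14 the CH2 on C-3.

The target is a cyclohexane-1,3,5-trione (C-1, C-2, C-3, C-4, C-5, C-9) whose three quaternary α-carbons are tied together by a tripod centred on C-7: C-6 reaches C-5, C-8 reaches C-1 and the C-10–C-11 arm reaches C-3. This gives a homoadamantane (one six-membered and two seven-membered rings), and a cyclopentane (C-3, C-11, C-12, C-13, C-14) is fused onto its C-3–C-11 bond. Six stereocentres (C-1, C-3, C-5, C-7, C-11, C-13) must be set as one enantiomer, with C-1, C-8 and the benzoyl carbon forming a crowded, fully substituted array. Once C-5 is fixed, C-1, C-3 and C-7 are dictated by the cage, but only if the C-7 arm is endo (turned toward C-3); the exo epimer, which kinetic ring closures favour, cannot close at all. C-11 and C-13 are the only centres that need real induction. A hidden constitutional problem is that C-3 and C-5 derive from two equivalent phloroglucinol carbons: one must take only prenyl, the other geranyl plus C-6. The triketone has no enolizable hydrogen and is cleaved by nucleophiles (retro-Claisen), the geranyl diene is sensitive to acid, electrophiles and metathesis, and the tertiary alcohol eliminates easily.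

The feature that makes the key step possible: if the C-3–C-11 and C-12–C-13 bonds are cut, C-3 becomes the central carbon of an enolizable C-2/C-4 diketone, which can be oxidized to a carbon radical. The units C-10/C-11/C-12 and C-14/C-13/C-15 are then two prenyl groups on C-7 and C-3. The two seven-membered rings and the cyclopentane are exactly the rings that a C-3 radical would close.

## Retrosynthesis

**18 ⇒ 17.** The O–C-15 bond is cut, giving the isopropenyl compound 17. Letting the cascade itself end in oxygen capture would expose the earlier C-12 radical to the same trap, so the cascade is run without oxygen and the alkene is hydrated afterwards. The forward step must hydrate a 1,1-disubstituted alkene at its more substituted carbon and leave the two trisubstituted geranyl alkenes alone.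

**17 ⇒ 16 (key).** The C-3–C-11 and C-12–C-13 bonds are cut, leaving the bicyclic enol 16 with two prenyl groups. Cutting C-1–C-8 or C-5–C-6 instead would leave a medium ring carrying the cyclopentane, and cutting only C-12–C-13 would leave the homoadamantane unsolved. This cut removes three rings and three stereocentres (C-3, C-11, C-13) at once. The forward reaction must generate the C-3 radical, close 7-exo then 5-exo, and select one face at C-11 and at C-13.

**16 ⇒ 15 ⇒ 14 ⇒ 12.** The 7-endo prenyl group is taken apart: C-11=C-12 by cross-metathesis (15), C-10–H by reductive removal of an allylic carbonate (14), and C-10–C-11 by vinyl addition to an aldehyde. That aldehyde carbon C-10 is stored as the aldol bond C-3–C-10 of the hydroxy-adamantane 12 (alcohol 13 is the unisolated link). The reason for this detour is that a 7-endo substituent cannot be installed directly; the cage 12 holds it.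

**12 ⇒ 11.** The aldol bond C-3–C-10 and the C-1–C-8 bond (enol plus β,β-dimethyl enal) are cut, giving the monocyclic dienone 11 with a single stereocentre. The forward step is stereoconvergent: C-7 is epimerizable next to the aldehyde and only its endo form can close the cage, so C-1, C-3 and C-7 all follow from C-5.

**11 ⇒ 10 ⇒ 9 + 4.** The C-3 prenyl group is traced to a prenyl ester on C-3 (10; decarboxylative prenylation), and the C-5–C-6 bond is cut to phenol 9 and bromo enal 4. The ester is the regiochemical switch: it makes C-3 an acyl-bearing, non-nucleophilic carbon, so C-5 is the only ring carbon that can accept 4. Without it the geranyl- and prenyl-bearing carbons cannot be told apart. The alkylation is the only catalyst-controlled stereochemical event of the route.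

**9 ⇒ 7 ⇒ 5 + 6; 4 ⇒ 2 ⇒ 1.** Carboxylation/esterification of the last free ring carbon of 7 (via carboxylate 8) and C-geranylation of the commercial benzophenone 5 with 6. The enal 4 comes from diol 2 (via hydroxy enal 3), made by reduction of the commercial malonate 1.

## Roads not taken

Alternative 1: The most obvious cut for a bicyclo[3.3.1]nonane-2,4,9-trione is C-1–C-2 plus C-4–C-5. The forward key step would be an Effenberger annulation of the cyclohexanone enol ether A1 to the trione A2, followed by bridgehead benzoylation at C-1 and prenylation at C-3 to reach 16. The three-carbon bridge is delivered anti to the C-7 prenyl group, so A2 has the exo configuration at C-7, which cannot enter the cascade. Acylation at the bridgehead next to the quaternary C-8 also needs enol protection and strong base (at least four more steps), and A1 would need its own asymmetric synthesis. The chosen plan gets endo from a cage and the benzoyl group from the starting material.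

Alternative 2: C-1–C-8 could be cut as an enol-plus-tertiary-cation bond, as in the presumed biosynthesis. The forward step would generate the C-8 cation from the isopropenyl group of the dearomatized lavandulyl ketone A3. The chair-like closure puts the C-7 prenyl group equatorial and gives the exo bicycle A4. A cation next to H-7 also scrambles C-7 by loss and return of a proton, the enol oxygens compete to form pyrans, and acid endangers the geranyl group. The prenyl group of A4 points away from C-3, so the cascade cannot start. The chosen plan makes C-1–C-8 by conjugate addition and lets ring strain select C-7.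

Alternative 3: The three acyl bonds C-1–C-2, C-1–C-9 and C-3–C-4 could be cut together (the cut that removes most bridges at once). The forward step would be a triple Claisen condensation of the cyclopentane triester A5. The last acylation forms a triketone without an acidic hydrogen, so no enolate drives the equilibrium and retro-Claisen cleavage wins. A5 would also need C-7, C-11 and C-13 set on a flexible chain with no cage to guide them. The chosen plan closes the trione by dearomatization and uses the finished trione ring to direct the rest.

Key step: step 10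

Assumption: geranyl means (2E)-3,7-dimethylocta-2,6-dien-1-yl and prenyl means 3-methylbut-2-en-1-yl; endo means the face of C-7 turned toward C-3; the absolute configuration of each compound is the one in its SMILES string.

## Route

Step 1
Reactants: 1 diethyl 2-(propan-2-ylidene)propanedioate
Product: 2 2-(propan-2-ylidene)propane-1,3-diol
Conditions: i-Bu2AlH, toluene, −78 to 0 °C
Reagents that add atoms: none
Why: 1,2-Reduction of both conjugated esters by the electrophilic hydride should give the allylic diol; no stereocentre is formed.

Step 2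
Reactants: 2 2-(propan-2-ylidene)propane-1,3-diol
Product: 4 2-(bromomethyl)-3-methylbut-2-enal, via 2-(hydroxymethyl)-3-methylbut-2-enal 3 (not isolated)
Conditions: MnO2, CH2Cl2, 25 °C, filtration; then PBr3, Et2O, −20 °C
Reagents that add atoms: phosphorus tribromide, BrP(Br)Br
Why: Allylic oxidation by MnO2 should stop after one of the two equivalent alcohols because the enal deactivates the second; PBr3 then converts the remaining primary allylic alcohol into the bromide (SN2).

Step 3
Reactants: 5 phenyl(2,4,6-trihydroxyphenyl)methanone; 6 geranyl bromide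
Product: 7 (3-geranyl-2,4,6-trihydroxyphenyl)(phenyl)methanone
Conditions: KOH, H2O, 0 to 25 °C
Reagents that add atoms: none
Why: C-alkylation of the phloroglucinol phenoxide in water (a protic medium favours C over O); the two free ring carbons of 5 are equivalent and a deficit of bromide should hold the reaction at the mono-geranyl stage.

Step 4
Reactants: 7 (3-geranyl-2,4,6-trihydroxyphenyl)(phenyl)methanone
Product: 9 prenyl 3-benzoyl-5-geranyl-2,4,6-trihydroxybenzoate, via potassium 3-benzoyl-5-geranyl-2,4,6-trihydroxybenzoate 8 (not isolated)
Conditions: KHCO3, CO2 (1 atm), DMF, 60 °C; then 1-bromo-3-methylbut-2-ene, 25 °C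
Reagents that add atoms: carbon dioxide, O=C=O; 1-bromo-3-methylbut-2-ene, CC(C)=CCBr
Why: Kolbe–Schmitt carboxylation at the only unsubstituted ring carbon, then SN2 esterification of the carboxylate; the ester makes the future C-3 a non-nucleophilic, acyl-bearing carbon and carries the prenyl group delivered to it in step 6.

Step 5
Reactants: 9 prenyl 3-benzoyl-5-geranyl-2,4,6-trihydroxybenzoate; 4 2-(bromomethyl)-3-methylbut-2-enal
Product: 10 prenyl (5S)-3-benzoyl-5-geranyl-5-(2-formyl-3-methylbut-2-en-1-yl)-2,4-dihydroxy-6-oxocyclohexa-1,3-diene-1-carboxylate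
Conditions: CsOH·H2O, N-(9-anthracenylmethyl)-O-allylcinchoninium or -cinchonidinium bromide (10 mol %, pseudoenantiomer chosen for the drawn configuration), toluene/CH2Cl2, −50 °C
Reagents that add atoms: none
Why: Alkylative dearomatization under asymmetric phase-transfer catalysis: C-5 is the only ring carbon without an acyl group, so the allylic bromide (SN2) can only attach there; the chiral ammonium ion pair should shield one face and set C-5.

Step 6
Reactants: 10 prenyl (5S)-3-benzoyl-5-geranyl-5-(2-formyl-3-methylbut-2-en-1-yl)-2,4-dihydroxy-6-oxocyclohexa-1,3-diene-1-carboxylate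
Product: 12 1-benzoyl-5-geranyl-10-hydroxy-8,8-dimethyl-3-prenyladamantane-2,4,9-trione (C-10 epimers; cage enantiomer as in the SMILES), via prenylated dienone 11 (not isolated)
Conditions: Pd(PPh3)4 (5 mol %), THF, 25 °C; then conc. aq. HCl, THF, 0 °C
Reagents that add atoms: none
Why: Tsuji decarboxylative allylation: zerovalent palladium ionizes the prenyl ester, CO2 is lost and the C-3 enolate attacks the unsubstituted terminus of the prenylpalladium cation; acid then drives aldol addition of the C-3 enol to the aldehyde and conjugate addition of the C-1 enol to the β,β-dimethyl enal, the acid-mediated route to hydroxy-adamantane cores of type A acylphloroglucinols. C-7 is epimerizable next to the aldehyde and only its endo form can close C-3–C-10, so the cage should funnel to one C-7 configuration; C-1 follows from C-5 because C-8 reaches C-1 only on the face that carries C-6.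

Step 7
Reactants: 12 1-benzoyl-5-geranyl-10-hydroxy-8,8-dimethyl-3-prenyladamantane-2,4,9-trione
Product: 14 methyl carbonate of 1-benzoyl-5-geranyl-4-hydroxy-7-endo-(1-hydroxyprop-2-en-1-yl)-8,8-dimethyl-3-prenylbicyclo[3.3.1]non-3-ene-2,9-dione (carbinol epimers), via allylic alcohol 13 (not isolated)
Conditions: CH2=CHMgBr, CeCl3, THF, −78 to −20 °C; then ClCO2Me, −78 °C
Reagents that add atoms: vinylmagnesium bromide, C=C[Mg]Br; methyl chloroformate, COC(=O)Cl
Why: Deprotonation of the C-10 hydroxyl starts a retro-aldol cleavage of C-3–C-10 (the diketone enolate leaves), and the freed 7-endo aldehyde should be captured by the weakly basic vinylcerium reagent faster than it epimerizes; the hard secondary alkoxide is then acylated while the chelated diketonate is left. The carbinol configuration is irrelevant because the oxygen is removed in step 8.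

Step 8
Reactants: 14 methyl carbonate of the 7-endo-(1-hydroxyprop-2-en-1-yl) bicycle
Product: 15 7-endo-allyl-1-benzoyl-5-geranyl-4-hydroxy-8,8-dimethyl-3-prenylbicyclo[3.3.1]non-3-ene-2,9-dione
Conditions: Pd(OAc)2 (5 mol %), PBu3, HCO2NH4, 1,4-dioxane, 60 °C
Reagents that add atoms: none
Why: Tsuji–Trost formate reduction: the allylpalladium formate loses CO2 and delivers hydride to the more substituted allyl terminus C-10, which should give the terminal alkene and leave C-7 untouched.

Step 9
Reactants: 15 7-endo-allyl-1-benzoyl-5-geranyl-4-hydroxy-8,8-dimethyl-3-prenylbicyclo[3.3.1]non-3-ene-2,9-dione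
Product: 16 1-benzoyl-5-geranyl-4-hydroxy-8,8-dimethyl-3,7-endo-diprenylbicyclo[3.3.1]non-3-ene-2,9-dione
Conditions: (H2IMes)(PCy3)Cl2Ru=CHPh (second-generation Grubbs catalyst, 5 mol %), 2-methyl-2-butene/CH2Cl2, 40 °C
Reagents that add atoms: 2-methyl-2-butene, CC=C(C)C
Why: Olefin cross-metathesis of the single monosubstituted alkene with 2-methyl-2-butene; the trisubstituted prenyl and geranyl alkenes react far more slowly, so their chain lengths should be kept.

Step 10
Reactants: 16 1-benzoyl-5-geranyl-4-hydroxy-8,8-dimethyl-3,7-endo-diprenylbicyclo[3.3.1]non-3-ene-2,9-dione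
Product: 17 the 15-anhydro (13-isopropenyl) cage: 1-benzoyl-5-geranyl-8,8,12,12-tetramethyl-13-(prop-1-en-2-yl) homoadamantane-2,4,9-trione with the cyclopentane C-3/C-11/C-12/C-13/C-14, C-12 on the C-4 side, H-11 cis to the C-13 substituent
Conditions: Mn(OAc)3·2H2O (2.2 equiv), Cu(OAc)2·H2O (1 equiv), degassed AcOH, 25 °C
Reagents that add atoms: none
Why: Trivalent manganese oxidizes the enol of the C-2/C-4 diketone (the only enolizable site of 16) to the C-3 radical; the reaction type is the manganese triacetate/copper diacetate oxidative radical cyclization of 2-alkyl-1,3-diketones, known also for cascades of prenylated acylphloroglucinols. The electrophilic C-3 radical adds to the inner alkene carbon C-11 of the 7-endo prenyl group held beneath it (7-exo-trig; this one bond closes both seven-membered rings of the homoadamantane) and gives the tertiary C-12 radical. C-12 then adds to C-13 of the C-3 prenyl group (5-exo-trig, cyclopentane), and the resulting tertiary C-15 radical, with no alkene in reach, is oxidized by divalent copper to the less substituted alkene. C-3 is set by the tether, since C-10 can deliver C-11 only to the endo face and C-14 is left exo. C-11 is set by the alkene face: the C-12 end should swing to the C-4/C-6 flank, away from the lower methyl group on C-8 and the benzoyl group. C-13 is set by the chair-like 5-exo transition state, which puts the isopropylidene carbon on the convex face, trans to C-10 and cis to H-11. The step needs the C-3 radical to ignore the geranyl group and the C-12 radical to cyclize before it is oxidized: the equatorial bridgehead geranyl chain cannot reach the radical lobe at C-3, and the 5-exo closure is accelerated by the quaternary C-3 and favoured by a low copper concentration.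

Step 11
Reactants: 17 the 15-anhydro (13-isopropenyl) cage
Product: 18 target CNP0164095.1: 1-benzoyl-5-geranyl-13-(2-hydroxypropan-2-yl)-8,8,12,12-tetramethyl homoadamantane-2,4,9-trione fused at C-3–C-11 to the cyclopentane, configuration as in the SMILES
Conditions: Co(acac)2 (20 mol %), PhSiH3, O2 (1 atm), i-PrOH, 25 °C
Reagents that add atoms: dioxygen, O=O
Why: Mukaiyama hydration (hydrogen-atom transfer from a cobalt hydride, capture of the tertiary radical by O2, reduction) places OH on C-15; the 1,1-disubstituted alkene should react ahead of the trisubstituted geranyl alkenes, and the neutral conditions spare the non-enolizable triketone.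

## Compound list

1 | diethyl 2-(propan-2-ylidene)propanedioate | CCOC(=O)C(=C(C)C)C(=O)OCC | starting material
2 | 2-(propan-2-ylidene)propane-1,3-diol | CC(C)=C(CO)CO | intermediate
3 | 2-(hydroxymethyl)-3-methylbut-2-enal | CC(C)=C(CO)C=O | intermediate
4 | 2-(bromomethyl)-3-methylbut-2-enal | CC(C)=C(CBr)C=O | intermediate
5 | phenyl(2,4,6-trihydroxyphenyl)methanone | O=C(c1ccccc1)c1c(O)cc(O)cc1O | starting material
6 | geranyl bromide, (2E)-1-bromo-3,7-dimethylocta-2,6-diene | CC(C)=CCC/C(C)=C/CBr | starting material
7 | (3-geranyl-2,4,6-trihydroxyphenyl)(phenyl)methanone | CC(C)=CCC/C(C)=C/Cc1c(O)cc(O)c(C(=O)c2ccccc2)c1O | intermediate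
8 | potassium 3-benzoyl-5-geranyl-2,4,6-trihydroxybenzoate | CC(C)=CCC/C(C)=C/Cc1c(O)c(C(=O)[O-])c(O)c(C(=O)c2ccccc2)c1O.[K+] | intermediate
9 | prenyl 3-benzoyl-5-geranyl-2,4,6-trihydroxybenzoate | CC(C)=CCC/C(C)=C/Cc1c(O)c(C(=O)OCC=C(C)C)c(O)c(C(=O)c2ccccc2)c1O | intermediate
10 | prenyl (5S)-3-benzoyl-5-geranyl-5-(2-formyl-3-methylbut-2-en-1-yl)-2,4-dihydroxy-6-oxocyclohexa-1,3-diene-1-carboxylate | CC(C)=CCC/C(C)=C/C[C@@]1(CC(C=O)=C(C)C)C(=O)C(C(=O)OCC=C(C)C)=C(O)C(C(=O)c2ccccc2)=C1O | intermediate
11 | (6S)-4-benzoyl-6-geranyl-6-(2-formyl-3-methylbut-2-en-1-yl)-3,5-dihydroxy-2-prenylcyclohexa-2,4-dien-1-one | CC(C)=CCC/C(C)=C/C[C@@]1(CC(C=O)=C(C)C)C(=O)C(CC=C(C)C)=C(O)C(C(=O)c2ccccc2)=C1O | intermediate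
12 | 1-benzoyl-5-geranyl-10-hydroxy-8,8-dimethyl-3-prenyladamantane-2,4,9-trione (C-10 epimers) | CC(C)=CCC/C(C)=C/C[C@]12C[C@@H]3C(C)(C)[C@](C(=O)c4ccccc4)(C1=O)C(=O)[C@](CC=C(C)C)(C2=O)C3O | intermediate
13 | 1-benzoyl-5-geranyl-4-hydroxy-7-endo-(1-hydroxyprop-2-en-1-yl)-8,8-dimethyl-3-prenylbicyclo[3.3.1]non-3-ene-2,9-dione (carbinol epimers) | CC(C)=CCC/C(C)=C/C[C@@]12C[C@@H](C(O)C=C)C(C)(C)[C@](C(=O)c3ccccc3)(C2=O)C(=O)C(CC=C(C)C)=C1O | intermediate
14 | methyl carbonate of 13 at the allylic hydroxyl | CC(C)=CCC/C(C)=C/C[C@@]12C[C@@H](C(OC(=O)OC)C=C)C(C)(C)[C@](C(=O)c3ccccc3)(C2=O)C(=O)C(CC=C(C)C)=C1O | intermediate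
15 | 7-endo-allyl-1-benzoyl-5-geranyl-4-hydroxy-8,8-dimethyl-3-prenylbicyclo[3.3.1]non-3-ene-2,9-dione | CC(C)=CCC/C(C)=C/C[C@@]12C[C@@H](CC=C)C(C)(C)[C@](C(=O)c3ccccc3)(C2=O)C(=O)C(CC=C(C)C)=C1O | intermediate
16 | 1-benzoyl-5-geranyl-4-hydroxy-8,8-dimethyl-3,7-endo-diprenylbicyclo[3.3.1]non-3-ene-2,9-dione | CC(C)=CCC/C(C)=C/C[C@@]12C[C@@H](CC=C(C)C)C(C)(C)[C@](C(=O)c3ccccc3)(C2=O)C(=O)C(CC=C(C)C)=C1O | intermediate
17 | 15-anhydro (13-isopropenyl) cage | CC(C)=CCC/C(C)=C/C[C@@]12C[C@H]3C[C@H]4C(C)(C)[C@H](C(C)=C)C[C@]4(C1=O)C(=O)[C@@](C(=O)c1ccccc1)(C2=O)C3(C)C | intermediate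
18 | CNP0164095.1 | CC(C)=CCC/C(C)=C/C[C@@]12C[C@H]3C[C@H]4C(C)(C)[C@H](C(C)(C)O)C[C@]4(C1=O)C(=O)[C@@](C(=O)c1ccccc1)(C2=O)C3(C)C | target

## Step count and least certain steps

Total: 11 steps (2 for fragment 4, 9 in the main line). Longest linear sequence: 9 steps (steps 3 to 11, from 5).

**Step 10 (key).** The C-12 radical may be oxidized by copper before the 5-exo closure; C-11 may be attacked from the other alkene face; the C-3 radical may be captured by the oxidant if the seven-membered closure is slow. Fallback, setting out from 16 and returning at 18: N-chlorosuccinimide chlorinates C-3 to give the 3-chloro-2,4-diketone F1. Atom-transfer radical cyclization (CuCl, tris(2-pyridylmethyl)amine, 1,2-dichloroethane, 60 °C) runs the same two closures without an external oxidant and ends in the cage tertiary chloride F2. Silver-assisted hydrolysis (AgOTf, aqueous acetone) converts F2 into 18, with no alkene stage and no hydration.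

**Step 5.** The ion pair may discriminate the two faces of C-5 poorly, and O-alkylation may compete. Fallback, setting out from 9 and returning at 12: alkylation with Bu4NBr in place of the chiral salt gives the racemic dienone F3. The conditions of step 6 convert it into the racemic cage alcohol F4, whose rigid shape suits preparative chromatography on a chiral stationary phase. The enantiomer 12 continues with step 7.

**Step 6.** The palladium-bound enolate may be protonated instead of C-prenylated, or prenylated on oxygen. In the acid stage the C-3 prenyl group may cyclize onto an enol oxygen, or the geranyl group onto itself. Fallback, setting out from 10 and returning at 11: Pd(PPh3)4 with morpholine as prenyl acceptor removes the ester as CO2 and gives the C-3 unsubstituted dienone F5. Its single free ring carbon is C-prenylated (1-bromo-3-methylbut-2-ene, aqueous KOH, 0 °C) to give 11, which is then taken through the acid stage alone.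

**Step 4.** Carboxylation of the benzoyl-deactivated ring may stay incomplete or revert on work-up, and the acidic phenols may be alkylated during esterification. Fallback, setting out from 7 and returning at 11: 7 is C-prenylated to the geranyl prenyl benzophenone F6 (1-bromo-3-methylbut-2-ene, aqueous KOH). Alkylation with 4 under the conditions of step 5 then gives 11 directly, at the price of a chromatographic separation from the constitutional isomer F7, which carries the formyl side chain on the prenyl-bearing carbon. The ester switch and the palladium stage of step 6 are then not needed.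

## Further compounds

F1 | step 10 | 1-benzoyl-3-chloro-5-geranyl-8,8-dimethyl-3,7-endo-diprenylbicyclo[3.3.1]nonane-2,4,9-trione (C-3 epimers) | CC(C)=CCC/C(C)=C/C[C@@]12C[C@@H](CC=C(C)C)C(C)(C)[C@](C(=O)c3ccccc3)(C2=O)C(=O)C(Cl)(CC=C(C)C)C1=O
F2 | step 10 | 15-chloro-15-deoxy analogue of 18 (tertiary chloride) | CC(C)=CCC/C(C)=C/C[C@@]12C[C@H]3C[C@H]4C(C)(C)[C@H](C(C)(C)Cl)C[C@]4(C1=O)C(=O)[C@@](C(=O)c1ccccc1)(C2=O)C3(C)C
F3 | step 5 | racemic 10 | CC(C)=CCC/C(C)=C/CC1(CC(C=O)=C(C)C)C(=O)C(C(=O)OCC=C(C)C)=C(O)C(C(=O)c2ccccc2)=C1O
F4 | step 5 | racemic 12 (relative configuration fixed by the cage) | CC(C)=CCC/C(C)=C/CC12CC3C(C)(C)C(C(=O)c4ccccc4)(C1=O)C(=O)C(CC=C(C)C)(C2=O)C3O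
F5 | step 6 | (6S)-4-benzoyl-6-geranyl-6-(2-formyl-3-methylbut-2-en-1-yl)-3,5-dihydroxycyclohexa-2,4-dien-1-one | CC(C)=CCC/C(C)=C/C[C@@]1(CC(C=O)=C(C)C)C(=O)C=C(O)C(C(=O)c2ccccc2)=C1O
F6 | step 4 | (3-geranyl-2,4,6-trihydroxy-5-prenylphenyl)(phenyl)methanone | CC(C)=CCC/C(C)=C/Cc1c(O)c(CC=C(C)C)c(O)c(C(=O)c2ccccc2)c1O
F7 | step 4 | 4-benzoyl-2-geranyl-6-(2-formyl-3-methylbut-2-en-1-yl)-3,5-dihydroxy-6-prenylcyclohexa-2,4-dien-1-one (constitutional isomer of 11) | CC(C)=CCC/C(C)=C/CC1=C(O)C(C(=O)c2ccccc2)=C(O)C(CC=C(C)C)(CC(C=O)=C(C)C)C1=O
A1 | alternative 1 | 2-geranyl-1-methoxy-5,5-dimethyl-4-prenylcyclohex-1-ene | COC1=C(C/C=C(C)/CCC=C(C)C)CC(CC=C(C)C)C(C)(C)C1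
A2 | alternative 1 | 5-geranyl-8,8-dimethyl-7-exo-prenylbicyclo[3.3.1]nonane-2,4,9-trione | CC(C)=CCC/C(C)=C/C[C@]12C[C@H](CC=C(C)C)C(C)(C)[C@H](C1=O)C(=O)CC2=O
A3 | alternative 2 | 4-benzoyl-6-geranyl-3,5-dihydroxy-6-[5-methyl-2-(prop-1-en-2-yl)hex-4-en-1-yl]-2-prenylcyclohexa-2,4-dien-1-one | CC(C)=CCC/C(C)=C/CC1(CC(CC=C(C)C)C(C)=C)C(=O)C(CC=C(C)C)=C(O)C(C(=O)c2ccccc2)=C1O
A4 | alternative 2 | 7-exo epimer of 16 | CC(C)=CCC/C(C)=C/C[C@@]12C[C@H](CC=C(C)C)C(C)(C)[C@](C(=O)c3ccccc3)(C2=O)C(=O)C(CC=C(C)C)=C1O
A5 | alternative 3 | dimethyl 2-geranyl-2-{2-[(cyclopentyl)methyl]-3,3-dimethyl-5-oxo-5-phenylpentyl}malonate, cyclopentyl = 3-(2-hydroxypropan-2-yl)-5-(methoxycarbonyl)-2,2-dimethylcyclopentyl | COC(=O)C(C(=O)OC)(C/C=C(C)/CCC=C(C)C)C[C@@H](C[C@H]1C(C)(C)[C@H](C(C)(C)O)C[C@@H]1C(=O)OC)C(C)(C)CC(=O)c1ccccc1
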